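**Assumption:** the sulfonium salt **8** and the silyl-protected aldehyde **14** are taken as purchasable (14 is otherwise one step from 4-hydroxybenzaldehyde with TBSCl/imidazole). Iridoid numbering is used throughout: C1 acetal CH, O2, C3=C4(CO2Me), C5 and C9 ring-fusion CH, C6=C7, C8 spiro carbon, C10 O–CH of the lactone ring, C11(=C13H–Ar), C12 lactone C=O. "Exo/convex" means the face carrying H-5 and H-9.

## Retrosynthetic overview

1. Target ⇐ phenol acetylation of prismatomerin ⇐ C4 methoxycarbonylation (trichloroacetylation, then methanolysis) of the tetracyclic enol ether **19**.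
2. **19** ⇐ one acid-triggered cascade from dialdehyde **18**: the dihydropyran closes as a lactol–enol ether, then the C1 lactol OH displaces the C13 carbinol (SN1′), closing the acetal THF ring and forming the E-arylidene.
3. **18** ⇐ osmylation and periodate cleavage of carbocyclic ring B in **16**; the α-(aryl-hydroxymethyl)butenolide ⇐ sulfenylation, aldol with **14**, and sulfoxide elimination on spirolactone **12**.
4. **12** (C8 quaternary centre, C6=C7) ⇐ substitutive spiroannulation of (1R,5R)-bicyclo[3.3.0]oct-7-en-2-one **7**: cyclopropylide, vinylcyclopropanol, PhSe⁺-induced ring expansion, Baeyer–Villiger with selenoxide elimination.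
5. **7** ⇐ Pd-catalysed enolate–vinyl iodide closure of (R)-**6** ⇐ ene-reductase reduction of achiral enone **3** ⇐ 3-ethoxycyclopentenone + propargyl Grignard. Ring order: cyclopentanone (ring A) → carbocyclic ring B → spiro-lactone → ring B cleaved, then dihydropyran and acetal THF together.

## Forward route

**Step 1**
Reactants: **1** 3-ethoxycyclopent-2-en-1-one; **2** propargyl bromide (as its Grignard reagent)
Product: **3** 3-(prop-2-yn-1-yl)cyclopent-2-en-1-one
Conditions: 2, Mg, HgCl2 (cat.), Et2O, 0 °C; add 1, −20 °C; then 1 M HCl, 0 °C
Reagents that add atoms: propargyl bromide, C#CCBr (C3H3 unit)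
Why: Stork–Danheiser sequence: the allenyl/propargyl Grignard adds 1,2 (SE2′) to the vinylogous ester, and acid hydrolysis/elimination gives the transposed β-substituted enone. No stereocentre is formed.

**Step 2**
Reactants: **3**
Product: **4** (R)-3-(prop-2-yn-1-yl)cyclopentan-1-one
Conditions: ene-reductase (Old Yellow Enzyme family, picked from a panel for the R product), NADP⁺ (cat.), glucose, glucose dehydrogenase, KPi pH 7, 5% DMSO, 30 °C
Reagents that add atoms: none
Why: Flavin-dependent ene-reductase trans-hydrogenation of the activated C=C: hydride goes to Cβ on one enantioface in the active site and sets C5. This is the same facial sense that gives (S)-3-methylcyclopentanone (the descriptor changes only through CIP priority). The unactivated alkyne is untouched and C5 cannot epimerise later.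

**Step 3**
Reactants: **4**
Product: **5** (R)-3-(3-iodoprop-2-yn-1-yl)cyclopentan-1-one
Conditions: NIS, AgNO3 (10 mol%), acetone, rt, dark
Reagents that add atoms: N-iodosuccinimide, O=C1CCC(=O)N1I
Why: Silver-acetylide-mediated electrophilic iodination of the terminal alkyne; the ketone is inert without acid.

**Step 4**
Reactants: **5**
Product: **6** (R)-3-[(Z)-3-iodoprop-2-en-1-yl]cyclopentan-1-one
Conditions: KO2CN=NCO2K, AcOH, pyridine/MeOH, rt
Reagents that add atoms: none
Why: Diimide syn-reduction of the iodoalkyne gives only the Z-vinyl iodide. A hydrazide-free diimide source is used so the ketone does not form a hydrazone.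

**Step 5**
Reactants: **6**
Product: **7** (1R,5R)-cis-bicyclo[3.3.0]oct-7-en-2-one
Conditions: Pd(PPh3)4 (10 mol%), t-BuOK (1.2 equiv), THF/t-BuOH, rt
Reagents that add atoms: none
Why: Pd(0)-catalysed intramolecular ketone α-alkenylation (enolate–vinyl iodide cyclopentene annulation). Only the C9 enolate can close a fused five-membered ring, and that ring must be cis-fused, so C5 dictates C9.

**Step 6**
Reactants: **7**; **8** cyclopropyldiphenylsulfonium tetrafluoroborate
Product: **9** oxaspiropentane (spiro-epoxide at the former C=O carbon; cyclopropane carbon exo, epoxide O endo)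
Conditions: 8, KOH, DMSO, rt
Reagents that add atoms: 8, C1CC1[S+](c1ccccc1)c1ccccc1.F[B-](F)(F)F (cyclopropylidene, C3H4)
Why: Sulfur-ylide (cyclopropylide) addition to the ketone followed by ring closure, a Corey–Chaykovsky-type epoxidation. Attack is from the convex face; the epoxide stereocentre is destroyed in the next step.

**Step 7**
Reactants: **9**
Product: **10** 2-[1-(trimethylsilyloxy)cyclopropyl]-cis-bicyclo[3.3.0]octa-2,7-diene (ring-fusion centres as in 7)
Conditions: LiNEt2, Et2O/hexane, 0 °C → rt; then TMSCl, Et3N
Reagents that add atoms: chlorotrimethylsilane, C[Si](C)(C)Cl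
Why: Lithium-amide syn-β-elimination of the epoxide to the cyclopropanolate. Only C7 has a hydrogen syn to the endo epoxide oxygen (at C9 that position is occupied by ring B), so the C8=C7 alkene forms regioselectively; the alkoxide is then silylated.

**Step 8**
Reactants: **10**
Product: **11** spiro-cyclobutanone (C8 spiro; C=O carbon exo, ring CH2 endo; 7-exo-phenylseleno)
Conditions: PhSeBr, CH2Cl2, −78 °C
Reagents that add atoms: phenylselenenyl bromide, Br[Se]c1ccccc1
Why: Selenonium-triggered cyclopropanol-to-cyclobutanone ring expansion (semipinacol, "substitutive spiroannulation"). PhSe⁺ adds to C7 from the convex face and the cyclopropane CH2 migrates anti onto C8 from the concave face, which sets the C8 quaternary centre. The trisubstituted alkene reacts irreversibly; any adduct at the ring-B alkene reverts.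

**Step 9**
Reactants: **11**
Product: **12** spiro γ-lactone (iridoid numbering 5S,8S,9S; lactone O exo, cis to H-9; C6=C7 and the ring-B alkene present)
Conditions: 30% H2O2, NaOH, MeOH/THF/H2O, 0 °C → rt; work-up at pH 4
Reagents that add atoms: hydrogen peroxide, OO (one O)
Why: Baeyer–Villiger oxidation of the strained cyclobutanone with migration of the quaternary C8 with retention, which places the lactone oxygen on the exo face. The selenide is oxidised at the same time and undergoes selenoxide syn-elimination; C6 is the only β-carbon with hydrogens, so C6=C7 forms.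

**Step 10**
Reactants: **12**
Product: **13** 11-(phenylthio) spirolactone (C11 epimers)
Conditions: LDA, THF, −78 °C; PhSSPh, HMPA
Reagents that add atoms: diphenyl disulfide, c1ccc(SSc2ccccc2)cc1
Why: Lactone enolate sulfenylation; the C11 configuration is irrelevant because it becomes sp² later.

**Step 11**
Reactants: **13**; **14** 4-(tert-butyldimethylsilyloxy)benzaldehyde
Product: **15** 11-(phenylthio)-11-[hydroxy(4-TBSO-phenyl)methyl] spirolactone (diastereomer mixture at C11/C13)
Conditions: LDA, THF, −78 °C; 14; AcOH quench at −78 °C
Reagents that add atoms: 14, O=Cc1ccc(O[Si](C)(C)C(C)(C)C)cc1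
Why: Aldol addition of the sulfur-stabilised lactone enolate. Both new centres are later removed, so no stereocontrol is needed; the cold quench prevents retro-aldol.

**Step 12**
Reactants: **15**
Product: **16** spiro-butenolide (C10=C11) carrying the 11-[hydroxy(4-TBSO-phenyl)methyl] group (C13 epimers)
Conditions: mCPBA (1.0 equiv), CH2Cl2, −78 °C; then toluene, CaCO3, 90 °C
Reagents that add atoms: none (the mCPBA oxygen leaves with PhSOH)
Why: Sulfide to sulfoxide, then thermal sulfoxide syn-elimination (dehydrosulfenylation). Elimination goes into the ring towards C10–H and away from the carbinol carbon, giving the conjugated butenolide; the sulfide is oxidised much faster than the alkenes at −78 °C.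

**Step 13**
Reactants: **16**
Product: **17** ring-B exo,cis-diol (OH on C1 and C3)
Conditions: OsO4 (2 mol%), NMO (1.1 equiv), acetone/H2O, 0 °C
Reagents that add atoms: osmium tetroxide, O=[Os](=O)(=O)=O (re-oxidised by NMO, C[N+]1([O-])CCOCC1; water)
Why: Upjohn dihydroxylation of the most electron-rich, least hindered alkene. The C6=C7 alkene is flanked by the spiro centre and carries an allylic acyloxy group, and the butenolide alkene is electron-poor. The new centres are cleaved in the next step.

**Step 14**
Reactants: **17**
Product: **18** dialdehyde (C9–CHO and C5–CH2–CHO; used crude)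
Conditions: NaIO4, THF/pH 7 buffer, 0 °C
Reagents that add atoms: none
Why: Periodate glycol cleavage opens ring B and unveils C1 and C3 at the aldehyde oxidation level.

**Step 15**
Reactants: **18**
Product: **19** tetracyclic enol ether (4-descarbomethoxy-O-TBS-prismatomerin; 1R,5R,8S,9S,10S, E)
Conditions: CSA (10 mol%), 4 Å MS, CH2Cl2, 0 °C → rt
Reagents that add atoms: none
Why: Acid-catalysed cascade. The C3 enol closes onto C1 to give the lactol–enol ether, then the C1–OH captures the aryl-stabilised allyl cation from C13–OH at C10 (SN1′, a vinylogous dehydrative etherification). C1 and C10 are fixed by the cage, since only cis-fused five-membered rings can form. A C9 epimer cannot cyclise and funnels back, and the E-arylidene is the thermodynamic isomer under these reversible conditions.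

**Step 16**
Reactants: **19**
Product: **20** 4-(trichloroacetyl) tetracycle
Conditions: Cl3CCOCl, pyridine, CH2Cl2, 0 °C → rt
Reagents that add atoms: trichloroacetyl chloride, ClC(=O)C(Cl)(Cl)Cl
Why: Electrophilic C-acylation of the enol ether β-carbon (C4) to give the push–pull β-alkoxyvinyl trichloromethyl ketone. There is no free OH, and the arylidene and C6=C7 alkenes are not nucleophilic enough to react.

**Step 17**
Reactants: **20**
Product: **21** prismatomerin
Conditions: K2CO3, MeOH, 0 °C → rt
Reagents that add atoms: methanol, CO (OMe)
Why: Haloform-type methanolysis of the trichloromethyl ketone gives the C4 methyl ester, and the same conditions cleave the aryl silyl ether. The resulting phenoxide deactivates the arylidene lactone towards conjugate addition, and the acetal is base-stable.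

**Step 18**
Reactants: **21**
Product: **22** 3-O-acetylprismatomerin (target)
Conditions: Ac2O, pyridine, DMAP (cat.), CH2Cl2, 0 °C
Reagents that add atoms: acetic anhydride, CC(=O)OC(C)=O
Why: Acetylation of the only free hydroxyl, the phenol.

## Compound list

1 | 3-ethoxycyclopent-2-en-1-one | CCOC1=CC(=O)CC1 | starting material
2 | propargyl bromide | C#CCBr | starting material
3 | 3-(prop-2-yn-1-yl)cyclopent-2-en-1-one | C#CCC1=CC(=O)CC1 | intermediate
4 | (R)-3-(prop-2-yn-1-yl)cyclopentan-1-one | O=C1CC[C@H](CC#C)C1 | intermediate
5 | (R)-3-(3-iodoprop-2-yn-1-yl)cyclopentan-1-one | O=C1CC[C@H](CC#CI)C1 | intermediate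
6 | (R)-3-[(Z)-3-iodoprop-2-en-1-yl]cyclopentan-1-one | O=C1CC[C@H](C/C=C\I)C1 | intermediate
7 | (1R,5R)-cis-bicyclo[3.3.0]oct-7-en-2-one | O=C1CC[C@@H]2CC=C[C@H]12 | intermediate
8 | cyclopropyldiphenylsulfonium tetrafluoroborate | C1CC1[S+](c1ccccc1)c1ccccc1.F[B-](F)(F)F | starting material
9 | oxaspiropentane of 7 (cyclopropane carbon exo, O endo) | C1CC12O[C@@]23CC[C@@H]4CC=C[C@H]34 | intermediate
10 | 2-[1-(trimethylsilyloxy)cyclopropyl]-cis-bicyclo[3.3.0]octa-2,7-diene | C[Si](C)(C)OC1(CC1)C2=CC[C@@H]3CC=C[C@H]23 | intermediate
11 | 7-exo-phenylseleno spiro-cyclobutanone (C=O carbon exo on C8) | O=C1CC[C@@]12[C@@H]([Se]c3ccccc3)C[C@@H]4CC=C[C@H]24 | intermediate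
12 | spiro γ-lactone, 5S,8S,9S (lactone O exo; C6=C7 and ring-B alkene) | O=C1CC[C@]2(O1)C=C[C@@H]3CC=C[C@H]23 | intermediate
13 | 11-(phenylthio) spirolactone (C11 epimers) | O=C1C(Sc4ccccc4)C[C@]2(O1)C=C[C@@H]3CC=C[C@H]23 | intermediate
14 | 4-(tert-butyldimethylsilyloxy)benzaldehyde | O=Cc1ccc(O[Si](C)(C)C(C)(C)C)cc1 | starting material
15 | aldol adduct (C11/C13 mixture) | O=C1C(Sc4ccccc4)(C(O)c5ccc(O[Si](C)(C)C(C)(C)C)cc5)C[C@]2(O1)C=C[C@@H]3CC=C[C@H]23 | intermediate
16 | spiro-butenolide with 11-[hydroxy(4-TBSO-phenyl)methyl] (C13 epimers) | O=C1C(C(O)c4ccc(O[Si](C)(C)C(C)(C)C)cc4)=C[C@]2(O1)C=C[C@@H]3CC=C[C@H]23 | intermediate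
17 | ring-B exo,cis-diol | O=C1C(C(O)c4ccc(O[Si](C)(C)C(C)(C)C)cc4)=C[C@]2(O1)C=C[C@@H]3C[C@@H](O)[C@@H](O)[C@H]23 | intermediate
18 | dialdehyde (C9–CHO, C5–CH2CHO) | O=C1C(C(O)c4ccc(O[Si](C)(C)C(C)(C)C)cc4)=C[C@]2(O1)C=C[C@H](CC=O)[C@@H]2C=O | intermediate
19 | tetracyclic enol ether (4-descarbomethoxy-O-TBS-prismatomerin) | C1=CO[C@@H]2O[C@H]3/C(=C\c4ccc(O[Si](C)(C)C(C)(C)C)cc4)C(=O)O[C@]34C=C[C@H]1[C@H]24 | intermediate
20 | 4-trichloroacetyl tetracycle | ClC(Cl)(Cl)C(=O)C1=CO[C@@H]2O[C@H]3/C(=C\c4ccc(O[Si](C)(C)C(C)(C)C)cc4)C(=O)O[C@]34C=C[C@H]1[C@H]24 | intermediate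
21 | prismatomerin | COC(=O)C1=CO[C@@H]2O[C@H]3/C(=C\c4ccc(O)cc4)C(=O)O[C@]34C=C[C@H]1[C@H]24 | intermediate
22 | 3-O-acetylprismatomerin (1R,5S,8S,9S,10S, E) | COC(=O)C1=CO[C@@H]2O[C@H]3/C(=C\c4ccc(OC(C)=O)cc4)C(=O)O[C@]34C=C[C@H]1[C@H]24 | target

## Summary

Total steps: 18. Longest linear sequence: 18 (fully linear from **1**; **8** and **14** are bought in).

Three steps most likely to fail, each with a fallback:

1. **Step 5 (Pd enolate–vinyl iodide closure).** Risks are base-induced loss of HI to the alkyne, the wrong enolate regiochemistry, and isomerisation of the β,γ-enone. Fallback: close ring B by π-acid chemistry instead. Convert iodoalkyne **5** to its silyl enol ethers and run a Au(I)-catalysed 5-endo-dig carbocyclisation; only the C8=C9 enol ether can cyclise and the other regioisomer is hydrolysed and recycled. The resulting vinyl iodide is then reduced to **7**.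

2. **Step 8 (PhSe⁺-induced ring expansion, with steps 6–7).** Risks are the facial sense at C8, competing selenenylation of the ring-B alkene, and base sensitivity of the β,γ-unsaturated ketone in step 6. Fallback: change the order of ring construction. Dihydroxylate ring B of **7** first and carry it as the exo-acetonide through the spiroannulation, so there is a plain cyclopentanone and no second alkene. Then cleave to the dialdehyde and build the 1-O-methyl dihydropyran (including the C4 ester) before the lactone sulfenylation/aldol chemistry, closing the C1–O–C10 bond last by acid-mediated transacetalisation/SN1′.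

3. **Step 15 (acid cascade to the tetracycle).** Risks are incomplete lactol–enol ether formation and side reactions of the benzylic cation or the unsubstituted enol ether. Fallback: do it stepwise under base. Acetylate the C13 carbinol of **16** before osmylation. After periodate cleavage, close the acetal ring by lactol oxa-Michael addition with E1cB loss of acetate (SN2′ on the Baylis–Hillman-type acetate, DABCO or Et3N). Then dehydrate the remaining C3 lactol separately (MsCl/Et3N) to reach **19**.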